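At the 10.0 h reading the teal run held 6.0% of target on 1 mol% of free catalyst, or about 6.00 turnovers (the turnover number, counted here from the target standing in the flask). The bench rule is to multiply turnovers per hour by hours, so I tried it.

the same everywhere: free catalyst 1 mol%

|  | starting material | partner | remark | time |
|---|---|---|---|---|
| teal | 0.050 M | 1.1 equiv | run made earlier |  |
| grey | 0.050 M | 0.55 equiv | run made earlier |  |
| ochre | 0.050 M | 2.2 equiv | run made earlier |  |
| Monday's | 0.050 M | 1.10 equiv | one stirred flow tank at steady state, fed with the mixture as stated, mean residence time 15 h |  |
| Wednesday's | 0.050 M | 1.10 equiv | everything together in a closed stirred flask, run for 15 h | 15 h |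
| Friday's | 0.050 M (fed, over 12.0 h) | 1.10 equiv | a stirred flask in which starting material is dosed at a steady rate over 12.0 h without added volume, worked up at 15 h | 15 h |
| Thursday's | 0.050 M | 1.10 equiv (fed, over 12.0 h) | a stirred flask in which partner is dosed at a steady rate over 12.0 h without added volume, worked up at 15 h | 15 h |

| run | time / h | target / % |
|---|---|---|
| teal | 0.667 | 0.8 |
| teal | 2.00 | 2.8 |
| teal | 3.00 | 3.0 |
| teal | 5.00 | 4.2 |
| teal | 6.00 | 4.4 |
| teal | 10.0 | 6.0 |
| grey | 2.50 | 1.1 |
| grey | 5.00 | 2.0 |
| grey | 8.00 | 2.1 |
| grey | 10.0 | 2.2 |
| grey | 12.0 | 2.5 |
| grey | 15.0 | 2.3 |
| ochre | 2.50 | 5.2 |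
| ochre | 5.00 | 7.1 |
| ochre | 8.00 | 8.0 |
| ochre | 10.0 | 9.7 |
| ochre | 12.0 | 10.1 |
| ochre | 15.0 | 9.6 |

(readings scatter by 0.5 percentage points)

- the stated concentrations are those of everything mixed, before any reaction; amounts are the same in each set-up
- the feed brings no volume worth counting
- the earlier runs were made in a closed, stirred flask

1. the set-up with the highest amount of target at the outlet or at the end, in percent of the starting material put in ("none" if the first two lie within 2 percentage points) (Monday's / Wednesday's / Friday's / Thursday's / none)
2. amount of target at the outlet or at the end, in percent of the starting material put in, Monday's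
3. amount of target at the outlet or at the end, in percent of the starting material put in, Wednesday's
4. amount of target at the outlet or at the end, in percent of the starting material put in, Friday's
5. amount of target at the outlet or at the end, in percent of the starting material put in, Thursday's

Teal's 2.8% at 2.00 h gives 1.40 h⁻¹, so the rule promises 21.0 turnovers in 15 h. The readings do not keep that pace: the rule gives 14.0 turnovers at 10.0 h, and teal read 6.00. The ochre run stayed near 9.80% from 10.0 h on. Ochre over grey at 15.0 h reads 4.17 for a partner ratio of 4.00, so I scaled the ochre level to 1.10 equiv and got a flat level of 4.90 turnovers. Teal's last reading stands 1.1 percentage points above that level, against a scatter of 0.5 points, so the level is an estimate from readings and not a bound.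

Dividing that level by the starting rate gives 3.50 h. This is the stall time, the flat-stretch turnovers over the turnovers per hour at the start. In these runs the bench rule serves for times short against it, and 15 h is 4.29 times the stall time.

My own reckoning used the stall time three ways:

- **Wednesday's closed flask:** the flat level times one minus exp(−time/stall time) gives 4.83%.
- **Monday's tank:** with a residence time also of 15 h, the flat level times residence/(residence + stall time) gives 3.97%.
- **Thursday's flask:** target trails the partner ramp, leaving a shortfall of 12.0% at work-up, so 4.31%.

I gave Friday's flask no number, because these runs never varied starting material. My call was "none", with Friday's open.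

The forecast differed from mine: Monday's 4.2%, Wednesday's 5.2%, and 3% for each dosed flask, ranging from 1.1% to 5%, with best none. Of the dosing it said: “Dosing does separate them.”

The flasks gave Monday's 3.99%, Wednesday's 5.12%, Friday's 5.00% and Thursday's 4.45%. The first two lay 0.12 points apart, so the best is none, as the forecast said.

    starting material + free catalyst ⇌ catalyst intermediate A (K = 17.0 M⁻¹, k = 3.57 M⁻¹ s⁻¹)
    catalyst intermediate A ⇌ catalyst intermediate B (K = 0.200, k = 0.0192 s⁻¹)
    partner + catalyst intermediate B → catalyst intermediate C (k = 0.0949 M⁻¹ s⁻¹)
    catalyst intermediate C → free catalyst + target (k = 0.0188 s⁻¹)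
    starting material + target → side product (k = 0.00155 M⁻¹ s⁻¹)

In Wednesday's flask the half-life of target by its step with starting material alone, starting material taken as charged, was 2.5 h, shorter than the 15 h run, and as a lifetime that is 3.61 h, beside the stall time of 3.50 h read from the earlier runs. Carried to Thursday's flask, the stall time's shortfall of 12.0% taken off Wednesday's 5.12% gives 4.51%, and Thursday's flask stood at 4.45%.

All runs were generated by integration from invented constants, and the scatter is random.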